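## Structural features

The target is an achiral compound with four benzene rings in a row. Ring A (a para-substituted phenol) is joined to ring B by a CH2CH2 bridge, ring B to ring C by a diaryl ether oxygen, and ring C to ring D by a second CH2CH2 bridge. Ring B is 1,3,5-trisubstituted (OMe, bridge, ether oxygen) and ring C is para-disubstituted. Ring D is a tetrasubstituted β-resorcylic acid with CO2H at C1, OH at C2, OMe at C4 and the bridge at C6. There is no stereocentre, so no stereochemical relationship has to be set or protected. The fragile part is ring D: a 2-hydroxy-4-alkoxybenzoic acid loses CO2 on heating or in acid, and the free phenols are oxidisable, so acid and phenols should be released last under neutral conditions. The real difficulty is the contiguous 1,2,6-substitution of ring D, with the carboxyl wedged between a hydroxyl and the bridge, together with the differentiation of its two oxygens. The key step uses the alternation of oxygen (C2, C4) and carbon substituents (C1, C6) on ring D. This is the pattern a 3,5,7-trioxo ester leaves when its C2 adds to the C7 ketone, so the C1–C6 bond of ring D (C2–C7 of the open chain) can be closed last on a chain that already carries rings A to C.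

## Logic of the disconnections

20 to 19. The two O–CH2Ph bonds (ring D ester, ring A ether) are cut. The acid and both phenols are then unveiled together by one neutral hydrogenolysis at the very end. The forward step only requires that nothing else in 19 is reducible; the diaryl ether, the methyl ethers and the saturated bridges meet this.

19 to 18. The O–CH3 bond at C4 of ring D is cut. This is the price of the polyketide folding, which delivers both ring D oxygens as hydroxyls. The forward step needs site selectivity between the 4-OH and the 2-OH. The 2-OH is held in a hydrogen bond to the ester carbonyl and flanked by it, so a weak base and one equivalent of methylating agent should discriminate.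

18 to 13 and 14. This is the key cut: the C1–C6 bond of ring D and the ester C–O bond are broken, which unfolds ring D to the open trioxo ester 16. Two of its carbonyls are stored as the dioxinone ring of 13. The gain is large: a crowded tetrasubstituted arene becomes a linear chain whose substituent positions are fixed by connectivity alone. The forward step must release 15 thermally, capture it with 14, and then fold 16 in the aldol mode (through 17) and not in the Claisen or lactone mode.

13 to 11 and 7. The C–C bond between the future C6 carbon of ring D (the chain ketone next to the bridge) and the terminal carbon of 11 is cut. This corresponds to acylation of dianion 12 at its terminal carbon. An N-methoxy-N-methylamide is chosen as the acyl donor because its tetrahedral adduct should survive until the quench. A more reactive donor (an acyl imidazole or chloride) would release the acidic triketone in the flask and consume a second equivalent of 12 by proton transfer. The demand is reaction at the terminal carbanion only; 12 is cheap and is used in excess.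

11 to 8 and 9. One C–C bond is cut, corresponding to acylation of dienolate 10 at its exocyclic carbon. This takes the dioxinone back to two bulk chemicals.

7 to 4 and 5. The bond between ring B and the CH2 of the first bridge is cut, corresponding to a B-alkyl Suzuki coupling through 6. This delivers the saturated bridge directly, so no alkene has to be hydrogenated while the benzyl ether is present. The borane meets only an amide and never an aldehyde, which alkyl-9-BBN reagents can reduce. The demand is clean oxidative addition at C–Br and no residual B–H.

4 to 3. The amide C–N bond is cut (OMe exchanged for N(OMe)Me). The exchange is placed before the coupling so that the methyl ester is not exposed to warm aqueous phosphate and the coupling product is already the acyl donor.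

3 to 1 and 2. The bond between the ether oxygen and ring B is cut. Ring C then arrives as 1 with its saturated three-carbon chain at the right oxidation level, so neither chain extension nor reduction is needed. Ring B acts as the boron partner in an oxidative copper coupling, so it needs no activating group. The demand is that the bromine survives, which room-temperature copper chemistry allows.

## Other disconnections considered

Alternative 1: The cut is in ring B, not ring D.
- Key step: dimethyl malonate A2 adds to the enone (E)-6-[4-(benzyloxy)phenyl]hex-3-en-2-one A1 in a Michael reaction. The methyl ketone then closes onto a malonate ester (Claisen), and hydrolysis with decarboxylation would give 5-{2-[4-(benzyloxy)phenyl]ethyl}cyclohexane-1,3-dione A3. A3 would be converted through its methyl enol ether and dehydrogenation into 3-{2-[4-(benzyloxy)phenyl]ethyl}-5-methoxyphenol A4, which still has to be O-arylated with a ring C unit.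
- In favour: the chemistry is cheap, free of transition metals and scalable. The 1,3,5-pattern follows from the construction, and the enol ether route differentiates the two ring B oxygens. On that point it is the equal of buying 2, and on avoiding palladium and boron for the ring A to ring B link it is the better.
- Against: ring B is purchasable with the correct pattern, and the hard ring D remains unsolved, so a ring D construction such as step 6 would still be needed. A1 needs its own preparation. The aromatisation must spare the electron-rich ring A and the benzyl ether. Because A4 is a phenol, ring C would have to be the electrophile and 1 could not be used as it is.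
- Structure: it forms no bond that the chosen plan finds difficult.
- Mechanism: it belongs to the same family (enolate condensation, then aromatisation) and should be equally reliable.
- Step economy: about five steps to A4, against two (steps 1 and 3) for the same connectivity, so it is clearly worse.

Alternative 2: The cut is the bond from C6 of ring D to the bridge carbon, with a transient lactone C–O bond.
- Key step: 2-(benzyloxy)-4-methoxybenzoic acid A5 and the styrene 1-{2-[4-(benzyloxy)phenyl]ethyl}-3-(4-ethenylphenoxy)-5-methoxybenzene A6 would couple under a divalent palladium catalyst with a divalent copper co-oxidant and air. Carboxylate-directed ortho palladation, alkene insertion and oxidative lactonisation would give 8-(benzyloxy)-3-[4-(3-{2-[4-(benzyloxy)phenyl]ethyl}-5-methoxyphenoxy)phenyl]-6-methoxy-1H-isochromen-1-one A7. One hydrogenation over Pd/C would then have to saturate C3–C4, cleave the benzylic lactone C–O bond and remove both benzyl groups to reach 20.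
- In favour: it is highly convergent. Ring D is bought with its oxygens already differentiated, so no selective methylation is needed (better than the chosen plan). A5 has a single ortho C–H, so the site is not in question. The count of about six to seven steps is lower than eight (better).
- Against: oxidative coupling of benzoic acids with styrenes turns over poorly and can branch between plain ortho-alkenylation, 6-endo closure to A7 and 5-exo closure to a benzylidene phthalide. An ortho-alkoxy, para-methoxy benzoic acid is prone to protodecarboxylation under hot acetate conditions. A6 is a late, valuable alkene that would be needed in excess. The lactone C–O hydrogenolysis is slower than benzyl cleavage and may stop at the dihydroisocoumarin.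
- Structure: more convergent than the chosen plan.
- Mechanism: less predictable, with three competing manifolds against one polar cascade whose selectivity has a clear electronic basis. Both plans end with a hydrogenolysis over Pd/C and are equal there.
- Step economy: better on paper.

Alternative 3: The cut is two ring D bonds, C1–C2 and C5–C6.
- Key step: benzyl 5-[4-(3-{2-[4-(benzyloxy)phenyl]ethyl}-5-methoxyphenoxy)phenyl]pent-2-ynoate A8 and (Z)-1,3-dimethoxy-1-(trimethylsilyloxy)buta-1,3-diene A9 would undergo a Diels–Alder reaction. The CH2 terminus of A9 bonds to the β-carbon of A8 and the ketene acetal carbon to the α-carbon. Loss of the acetal methoxy group and of silicon would give benzyl 2-hydroxy-4-methoxy-6-{2-[4-(3-{2-[4-(benzyloxy)phenyl]ethyl}-5-methoxyphenoxy)phenyl]ethyl}benzoate A10, which is identical with 19.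
- In favour: regiochemistry is fixed by polarity matching. The 4-OMe and 2-OH arrive differentiated, so step 7 disappears (better). Two ring bonds form in one step, against one in the chosen plan (better in bond count).
- Against: a β-alkyl ynoate is a weak dienophile, and the heat it needs is close to where A9 suffers silyl migration, hydrolysis or polymerisation. A9 must be made fresh in two steps and used in excess. A8 needs about three steps from 7 (reduction to the aldehyde level, alkyne homologation, carboxylation), against one step from 7 to 13.
- Structure: it reaches the same late intermediate and has the same final step, so it is equal there.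
- Mechanism: a pericyclic step with secure orientation but uncertain rate, against a polar cascade with secure rate but a mode selectivity to control.
- Step economy: from 7 it needs about four linear steps plus two for A9 to reach 19, against three (steps 5 to 7) plus one for 11, so the chosen plan is shorter.

Key step: step 6

Assumption: 20 has no stereocentre, so no stereocontrol is planned; 1, 2, 5, 8, 9 and 14 are treated as purchasable.

Step 1
Reactants: 1 methyl 3-(4-hydroxyphenyl)propanoate; 2 (3-bromo-5-methoxyphenyl)boronic acid
Product: 3 methyl 3-[4-(3-bromo-5-methoxyphenoxy)phenyl]propanoate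
Conditions: Cu(OAc)2 (2 equiv), pyridine (5 equiv), 4 Å MS, CH2Cl2, dry air, rt
Reagents that add atoms: none
Why: Chan–Lam oxidative O-arylation: the aryl group of 2 is transferred to divalent copper, the phenoxide of 1 binds, and C–O reductive elimination from a trivalent copper intermediate should give the diaryl ether. An unhindered para-alkylphenol and a meta-substituted arylboronic acid are a standard pairing, and room-temperature copper chemistry leaves the C–Br bond and the methyl ester untouched.

Step 2
Reactants: 3 methyl 3-[4-(3-bromo-5-methoxyphenoxy)phenyl]propanoate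
Product: 4 3-[4-(3-bromo-5-methoxyphenoxy)phenyl]-N-methoxy-N-methylpropanamide
Conditions: MeNH(OMe)·HCl (1.5 equiv), i-PrMgCl (3 equiv), THF, −20 to 0 °C; aq NH4Cl
Reagents that add atoms: N,O-dimethylhydroxylamine hydrochloride, CNOC.Cl
Why: Ester aminolysis by the chloromagnesium amide generated in the flask (Weinreb amide synthesis). Below 0 °C the Grignard reagent is consumed by the ammonium salt far faster than it could exchange with the unactivated aryl bromide.

Step 3
Reactants: 5 1-(benzyloxy)-4-vinylbenzene; 4 3-[4-(3-bromo-5-methoxyphenoxy)phenyl]-N-methoxy-N-methylpropanamide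
Product: 7 3-[4-(3-{2-[4-(benzyloxy)phenyl]ethyl}-5-methoxyphenoxy)phenyl]-N-methoxy-N-methylpropanamide, via alkylborane 6 (not isolated)
Conditions: 5 (1.3 equiv), 9-BBN (1.2 equiv), THF, 0 °C to rt; then 4 (1 equiv), PdCl2(dppf) (5 mol %), K3PO4 (3 M aq, 3 equiv), DMF, 65 °C
Reagents that add atoms: none
Why: Anti-Markovnikov hydroboration of 5 with 9-BBN gives the primary alkylborane 6, which should couple with 4 in a B-alkyl Suzuki–Miyaura reaction (oxidative addition of zerovalent palladium into C–Br, base-assisted alkyl transfer from boron, reductive elimination). Keeping 5 in slight excess over 9-BBN leaves no B–H to attack the amide, and the bidentate dppf ligand disfavours β-hydride elimination from the alkylpalladium intermediate.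

Step 4
Reactants: 8 2,2,6-trimethyl-4H-1,3-dioxin-4-one; 9 acetyl chloride
Product: 11 2,2-dimethyl-6-(2-oxopropyl)-4H-1,3-dioxin-4-one, via lithium dienolate 10 (not isolated)
Conditions: 8 (2 equiv), LiN(SiMe3)2 (2 equiv), THF, −78 °C; then 9 (1 equiv), −78 to −20 °C; aq NH4Cl
Reagents that add atoms: none
Why: Deprotonation of the C6 methyl group gives the cross-conjugated dienolate 10, which should be C-acylated at its exocyclic carbon by 9 (vinylogous Claisen-type acylation of a dioxinone dienolate). Because 11 is more acidic than 8, the second equivalent of 10 serves as base and should be recovered as 8.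

Step 5
Reactants: 11 2,2-dimethyl-6-(2-oxopropyl)-4H-1,3-dioxin-4-one; 7 3-[4-(3-{2-[4-(benzyloxy)phenyl]ethyl}-5-methoxyphenoxy)phenyl]-N-methoxy-N-methylpropanamide
Product: 13 6-{2,4-dioxo-6-[4-(3-{2-[4-(benzyloxy)phenyl]ethyl}-5-methoxyphenoxy)phenyl]hexyl}-2,2-dimethyl-4H-1,3-dioxin-4-one, via dilithium dianion 12 (not isolated)
Conditions: 11 (2.5 equiv), LiN(i-Pr)2 (5 equiv), THF, −78 °C; then 7 (1 equiv), −78 to −20 °C; aq NH4Cl/HCl (pH 3); used crude
Reagents that add atoms: none
Why: Twofold deprotonation of 11 gives dianion 12, whose terminal carbon (the last formed and most basic site) should attack the amide carbonyl of 7, a Claisen-type acylation of a 1,3-dicarbonyl dianion by a Weinreb amide. The chelated tetrahedral adduct should persist until the acidic quench, so the acidic triketone 13 never coexists with 12 and neither proton-transfer quench nor double addition is expected. 13 is taken on without chromatography because silica can trigger premature cyclisation.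

Step 6
Reactants: 13 6-{2,4-dioxo-6-[4-(3-{2-[4-(benzyloxy)phenyl]ethyl}-5-methoxyphenoxy)phenyl]hexyl}-2,2-dimethyl-4H-1,3-dioxin-4-one; 14 benzyl alcohol
Product: 18 benzyl 2,4-dihydroxy-6-{2-[4-(3-{2-[4-(benzyloxy)phenyl]ethyl}-5-methoxyphenoxy)phenyl]ethyl}benzoate, via acylketene 15 (not isolated), via benzyl trioxo ester 16 (not isolated), via aldol carbinol 17 (not isolated)
Conditions: 14 (2 equiv), PhMe, 110 °C; then Cs2CO3 (3 equiv), i-PrOH/CH2Cl2, rt; then HCl (4 M in dioxane, to pH 2), rt
Reagents that add atoms: none
Why: At 110 °C the dioxinone ring of 13 should fragment by a retro-hetero-Diels–Alder reaction, expelling acetone and leaving acylketene 15, which the excess of 14 captures at the ketene carbon to give trioxo ester 16. Cs2CO3 then deprotonates C2 of 16 (the methylene between the ester and the C3 ketone, chain numbering), and this carbon adds to the C7 ketone to give carbinol 17; the bond formed is C1–C6 of ring D. The ring closes in a 6-exo-trig (enolendo) aldol mode, and acid then removes water from 17, after which the dione enolises to the resorcinol ring of 18. The closest known reaction type is thermolysis of diketo-dioxinones in the presence of an alcohol, followed by carbonate-mediated cycloaromatisation of the resulting 3,5,7-trioxo ester to a resorcylate. No stereocentre is created: the two centres of 17 are transient and vanish on aromatisation. The step needs the aldol mode (C2 onto C7) to win over Claisen closure (C6 onto the ester carbonyl, leading to an acylphloroglucinol) and over lactonisation to a 4-hydroxy-2-pyranone. In 16 the C3/C5 diketone is enolised and chelated, so C7 is the only free ketone, and a benzyl ester within an enolised β-keto ester is a poor acyl acceptor under a mild carbonate base; the excess of 14 during the thermolysis suppresses ring closure of 15 onto its own enol oxygen.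

Step 7
Reactants: 18 benzyl 2,4-dihydroxy-6-{2-[4-(3-{2-[4-(benzyloxy)phenyl]ethyl}-5-methoxyphenoxy)phenyl]ethyl}benzoate
Product: 19 benzyl 2-hydroxy-4-methoxy-6-{2-[4-(3-{2-[4-(benzyloxy)phenyl]ethyl}-5-methoxyphenoxy)phenyl]ethyl}benzoate
Conditions: MeI (1.1 equiv), K2CO3 (1.5 equiv), acetone, rt
Reagents that add atoms: iodomethane, CI
Why: Williamson O-methylation with a weak base. The 4-OH is the more acidic and unhindered phenol, whereas the 2-OH is tied into a six-membered hydrogen bond with the ester carbonyl and shielded by it, so one equivalent of MeI should give the 4-methyl ether selectively.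

Step 8
Reactants: 19 benzyl 2-hydroxy-4-methoxy-6-{2-[4-(3-{2-[4-(benzyloxy)phenyl]ethyl}-5-methoxyphenoxy)phenyl]ethyl}benzoate
Product: 20 2-hydroxy-6-[2-(4-{3-[2-(4-hydroxyphenyl)ethyl]-5-methoxyphenoxy}phenyl)ethyl]-4-methoxybenzoic acid
Conditions: H2 (1 atm), Pd/C (10 %), EtOAc/MeOH, rt
Reagents that add atoms: none
Why: Catalytic hydrogenolysis should cleave both benzylic C–O bonds (ester and aryl ether) in one neutral operation at room temperature, which avoids decarboxylation of the β-resorcylic acid. The diaryl ether, the methyl ethers and the saturated bridges are inert under these conditions.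

Compound list

1 | methyl 3-(4-hydroxyphenyl)propanoate | COC(=O)CCc1ccc(O)cc1 | starting material
2 | (3-bromo-5-methoxyphenyl)boronic acid | COc1cc(Br)cc(B(O)O)c1 | starting material
3 | methyl 3-[4-(3-bromo-5-methoxyphenoxy)phenyl]propanoate | COC(=O)CCc1ccc(Oc2cc(Br)cc(OC)c2)cc1 | intermediate
4 | 3-[4-(3-bromo-5-methoxyphenoxy)phenyl]-N-methoxy-N-methylpropanamide | CON(C)C(=O)CCc1ccc(Oc2cc(Br)cc(OC)c2)cc1 | intermediate
5 | 1-(benzyloxy)-4-vinylbenzene | C=Cc1ccc(OCc2ccccc2)cc1 | starting material
6 | 9-{2-[4-(benzyloxy)phenyl]ethyl}-9-borabicyclo[3.3.1]nonane (not isolated) | C(Cc1ccc(OCc2ccccc2)cc1)B1C2CCCC1CCC2 | intermediate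
7 | 3-[4-(3-{2-[4-(benzyloxy)phenyl]ethyl}-5-methoxyphenoxy)phenyl]-N-methoxy-N-methylpropanamide | CON(C)C(=O)CCc1ccc(Oc2cc(OC)cc(CCc3ccc(OCc4ccccc4)cc3)c2)cc1 | intermediate
8 | 2,2,6-trimethyl-4H-1,3-dioxin-4-one | CC1=CC(=O)OC(C)(C)O1 | starting material
9 | acetyl chloride | CC(=O)Cl | starting material
10 | lithium 2,2-dimethyl-6-methylidene-6H-1,3-dioxin-4-olate, the dienolate of 8 (not isolated) | [Li+].C=C1C=C([O-])OC(C)(C)O1 | intermediate
11 | 2,2-dimethyl-6-(2-oxopropyl)-4H-1,3-dioxin-4-one | CC(=O)CC1=CC(=O)OC(C)(C)O1 | intermediate
12 | dilithium 6-(2-oxidoprop-2-en-1-ylidene)-2,2-dimethyl-6H-1,3-dioxin-4-olate, the dianion of 11 (not isolated) | [Li+].[Li+].C=C([O-])C=C1C=C([O-])OC(C)(C)O1 | intermediate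
13 | 6-{2,4-dioxo-6-[4-(3-{2-[4-(benzyloxy)phenyl]ethyl}-5-methoxyphenoxy)phenyl]hexyl}-2,2-dimethyl-4H-1,3-dioxin-4-one | CC1(C)OC(CC(=O)CC(=O)CCc2ccc(Oc3cc(OC)cc(CCc4ccc(OCc5ccccc5)cc4)c3)cc2)=CC(=O)O1 | intermediate
14 | benzyl alcohol | OCc1ccccc1 | starting material
15 | 9-[4-(3-{2-[4-(benzyloxy)phenyl]ethyl}-5-methoxyphenoxy)phenyl]non-1-ene-1,3,5,7-tetrone, the acylketene (not isolated) | O=C=CC(=O)CC(=O)CC(=O)CCc1ccc(Oc2cc(OC)cc(CCc3ccc(OCc4ccccc4)cc3)c2)cc1 | intermediate
16 | benzyl 9-[4-(3-{2-[4-(benzyloxy)phenyl]ethyl}-5-methoxyphenoxy)phenyl]-3,5,7-trioxononanoate (not isolated) | O=C(CC(=O)CC(=O)CC(=O)CCc1ccc(Oc2cc(OC)cc(CCc3ccc(OCc4ccccc4)cc3)c2)cc1)OCc1ccccc1 | intermediate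
17 | benzyl 2-hydroxy-4,6-dioxo-2-{2-[4-(3-{2-[4-(benzyloxy)phenyl]ethyl}-5-methoxyphenoxy)phenyl]ethyl}cyclohexane-1-carboxylate, mixture of stereoisomers and enol forms, both centres lost on aromatisation (not isolated) | O=C(OCc1ccccc1)C1C(=O)CC(=O)CC1(O)CCc1ccc(Oc2cc(OC)cc(CCc3ccc(OCc4ccccc4)cc3)c2)cc1 | intermediate
18 | benzyl 2,4-dihydroxy-6-{2-[4-(3-{2-[4-(benzyloxy)phenyl]ethyl}-5-methoxyphenoxy)phenyl]ethyl}benzoate | O=C(OCc1ccccc1)c1c(O)cc(O)cc1CCc1ccc(Oc2cc(OC)cc(CCc3ccc(OCc4ccccc4)cc3)c2)cc1 | intermediate
19 | benzyl 2-hydroxy-4-methoxy-6-{2-[4-(3-{2-[4-(benzyloxy)phenyl]ethyl}-5-methoxyphenoxy)phenyl]ethyl}benzoate | O=C(OCc1ccccc1)c1c(O)cc(OC)cc1CCc1ccc(Oc2cc(OC)cc(CCc3ccc(OCc4ccccc4)cc3)c2)cc1 | intermediate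
20 | 2-hydroxy-6-[2-(4-{3-[2-(4-hydroxyphenyl)ethyl]-5-methoxyphenoxy}phenyl)ethyl]-4-methoxybenzoic acid | COc1cc(CCc2ccc(O)cc2)cc(Oc2ccc(CCc3cc(OC)cc(O)c3C(=O)O)cc2)c1 | target

Total step count: 8. Longest linear sequence: 7 steps (1, 2, 3, 5, 6, 7, 8); step 4 is a one-step branch.

Least certain steps

Step 6 (key step). The ketene may be captured by an enol oxygen of its own chain (lactonisation to a pyranone) faster than by the alcohol. The trioxo ester may also fold in the Claisen mode, or dehydration may remain incomplete. The chain has several nucleophilic and electrophilic sites and only the base and the ester type steer it. The fallback sets out from 13 and avoids ketene release altogether. Et3N in CH2Cl2 at rt, followed by brief acid treatment, should cyclise and aromatise the chain with the dioxinone ring intact. The nucleophile is then the dioxinone C5 carbon, and no ester carbonyl is available for a Claisen closure. This would give the acetonide-protected resorcylate 5-{2-[4-(3-{2-[4-(benzyloxy)phenyl]ethyl}-5-methoxyphenoxy)phenyl]ethyl}-7-hydroxy-2,2-dimethyl-4H-1,3-benzodioxin-4-one F1. Its only free hydroxyl is methylated (MeI, K2CO3, acetone) to 5-{2-[4-(3-{2-[4-(benzyloxy)phenyl]ethyl}-5-methoxyphenoxy)phenyl]ethyl}-7-methoxy-2,2-dimethyl-4H-1,3-benzodioxin-4-one F2. Opening of the benzodioxinone with sodium benzyloxide (14, NaH, THF) returns to the route at 19, which also bypasses the selectivity question of step 7.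

Step 5. The dianion may act as a base toward the α-CH2 of the amide instead of adding to it. It may also react through its internal carbon, or decompose on warming before the acylation is complete; in each case conversion to the triketone would be low. The fallback sets out from 7 and 11 and replaces acylation by aldol addition plus oxidation. Reduction of 7 with i-Bu2AlH (THF, −78 °C) gives 3-[4-(3-{2-[4-(benzyloxy)phenyl]ethyl}-5-methoxyphenoxy)phenyl]propanal F3. Addition of dianion 12 to F3 at −78 °C gives racemic 6-{4-hydroxy-2-oxo-6-[4-(3-{2-[4-(benzyloxy)phenyl]ethyl}-5-methoxyphenoxy)phenyl]hexyl}-2,2-dimethyl-4H-1,3-dioxin-4-one F4. Oxidation of the secondary alcohol with Dess–Martin periodinane (CH2Cl2, rt) returns to the route at 13.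

Step 1. Protodeboronation, oxidative homocoupling or hydroxylation of the boronic acid may outrun the C–O coupling, and turnover at copper may be slow, leaving the phenol unconverted. The fallback does not start from a numbered compound: 1 and 2 are replaced by two commercial compounds, and it rejoins the route at 4, making step 2 unnecessary. 3-Bromo-5-methoxyphenol F5 and 4-fluorobenzaldehyde F6 undergo nucleophilic aromatic substitution (K2CO3, DMF, 120 °C) to 4-(3-bromo-5-methoxyphenoxy)benzaldehyde F7. Horner–Wadsworth–Emmons olefination with diethyl {2-[methoxy(methyl)amino]-2-oxoethyl}phosphonate (NaH, THF, 0 °C to rt) gives (E)-3-[4-(3-bromo-5-methoxyphenoxy)phenyl]-N-methoxy-N-methylprop-2-enamide F8. Homogeneous hydrogenation (H2, RhCl(PPh3)3, PhH/EtOH) saturates the alkene without touching C–Br or N–O and delivers 4. This costs one extra step.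

Step 3. The alkylborane may lose boron by protonolysis or the alkylpalladium may undergo β-hydride elimination, and the aryl bromide may be reduced instead of coupled; residual B–H could also attack the amide. The fallback sets out from 4 and 5 and forms the bridge as an alkene first. A Heck reaction (Pd(OAc)2, P(o-tol)3, K2CO3, DMF, 100 °C) gives 3-[4-(3-{(E)-2-[4-(benzyloxy)phenyl]ethenyl}-5-methoxyphenoxy)phenyl]-N-methoxy-N-methylpropanamide F9. Diimide reduction (TsNHNH2, NaOAc, THF/H2O, reflux) saturates the stilbene double bond without hydrogenolysis of the benzyl ether and returns to the route at 7.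

Further compounds

F1 | step 6 | 5-{2-[4-(3-{2-[4-(benzyloxy)phenyl]ethyl}-5-methoxyphenoxy)phenyl]ethyl}-7-hydroxy-2,2-dimethyl-4H-1,3-benzodioxin-4-one | CC1(C)OC(=O)c2c(CCc3ccc(Oc4cc(OC)cc(CCc5ccc(OCc6ccccc6)cc5)c4)cc3)cc(O)cc2O1
F2 | step 6 | 5-{2-[4-(3-{2-[4-(benzyloxy)phenyl]ethyl}-5-methoxyphenoxy)phenyl]ethyl}-7-methoxy-2,2-dimethyl-4H-1,3-benzodioxin-4-one | CC1(C)OC(=O)c2c(CCc3ccc(Oc4cc(OC)cc(CCc5ccc(OCc6ccccc6)cc5)c4)cc3)cc(OC)cc2O1
F3 | step 5 | 3-[4-(3-{2-[4-(benzyloxy)phenyl]ethyl}-5-methoxyphenoxy)phenyl]propanal | O=CCCc1ccc(Oc2cc(OC)cc(CCc3ccc(OCc4ccccc4)cc3)c2)cc1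
F4 | step 5 | 6-{4-hydroxy-2-oxo-6-[4-(3-{2-[4-(benzyloxy)phenyl]ethyl}-5-methoxyphenoxy)phenyl]hexyl}-2,2-dimethyl-4H-1,3-dioxin-4-one (racemic) | CC1(C)OC(CC(=O)CC(O)CCc2ccc(Oc3cc(OC)cc(CCc4ccc(OCc5ccccc5)cc4)c3)cc2)=CC(=O)O1
F5 | step 1 | 3-bromo-5-methoxyphenol | COc1cc(O)cc(Br)c1
F6 | step 1 | 4-fluorobenzaldehyde | O=Cc1ccc(F)cc1
F7 | step 1 | 4-(3-bromo-5-methoxyphenoxy)benzaldehyde | COc1cc(Br)cc(Oc2ccc(C=O)cc2)c1
F8 | step 1 | (E)-3-[4-(3-bromo-5-methoxyphenoxy)phenyl]-N-methoxy-N-methylprop-2-enamide | CON(C)C(=O)/C=C/c1ccc(Oc2cc(Br)cc(OC)c2)cc1
F9 | step 3 | 3-[4-(3-{(E)-2-[4-(benzyloxy)phenyl]ethenyl}-5-methoxyphenoxy)phenyl]-N-methoxy-N-methylpropanamide | CON(C)C(=O)CCc1ccc(Oc2cc(OC)cc(/C=C/c3ccc(OCc4ccccc4)cc3)c2)cc1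
A1 | alternative 1 | (E)-6-[4-(benzyloxy)phenyl]hex-3-en-2-one | CC(=O)/C=C/CCc1ccc(OCc2ccccc2)cc1
A2 | alternative 1 | dimethyl malonate | COC(=O)CC(=O)OC
A3 | alternative 1 | 5-{2-[4-(benzyloxy)phenyl]ethyl}cyclohexane-1,3-dione | O=C1CC(=O)CC(CCc2ccc(OCc3ccccc3)cc2)C1
A4 | alternative 1 | 3-{2-[4-(benzyloxy)phenyl]ethyl}-5-methoxyphenol | COc1cc(O)cc(CCc2ccc(OCc3ccccc3)cc2)c1
A5 | alternative 2 | 2-(benzyloxy)-4-methoxybenzoic acid | COc1ccc(C(=O)O)c(OCc2ccccc2)c1
A6 | alternative 2 | 1-{2-[4-(benzyloxy)phenyl]ethyl}-3-(4-ethenylphenoxy)-5-methoxybenzene | C=Cc1ccc(Oc2cc(OC)cc(CCc3ccc(OCc4ccccc4)cc3)c2)cc1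
A7 | alternative 2 | 8-(benzyloxy)-3-[4-(3-{2-[4-(benzyloxy)phenyl]ethyl}-5-methoxyphenoxy)phenyl]-6-methoxy-1H-isochromen-1-one | COc1cc(OCc2ccccc2)c2c(c1)C=C(c1ccc(Oc3cc(OC)cc(CCc4ccc(OCc5ccccc5)cc4)c3)cc1)OC2=O
A8 | alternative 3 | benzyl 5-[4-(3-{2-[4-(benzyloxy)phenyl]ethyl}-5-methoxyphenoxy)phenyl]pent-2-ynoate | O=C(OCc1ccccc1)C#CCCc1ccc(Oc2cc(OC)cc(CCc3ccc(OCc4ccccc4)cc3)c2)cc1
A9 | alternative 3 | (Z)-1,3-dimethoxy-1-(trimethylsilyloxy)buta-1,3-diene | C=C(OC)/C=C(/OC)O[Si](C)(C)C
A10 | alternative 3 | benzyl 2-hydroxy-4-methoxy-6-{2-[4-(3-{2-[4-(benzyloxy)phenyl]ethyl}-5-methoxyphenoxy)phenyl]ethyl}benzoate (identical with 19) | O=C(OCc1ccccc1)c1c(O)cc(OC)cc1CCc1ccc(Oc2cc(OC)cc(CCc3ccc(OCc4ccccc4)cc3)c2)cc1
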